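**Plan**
Retrosynthesis: the 4-nitrobenzyl ester on ring C is removed first, then the two aryl C2–O bonds of ring B and ring C are cut (twofold ester-directed C–H oxygenation), then the B–C and A–B aryl ester C(=O)–O bonds, and last the C6–CH3 bond of ring A.
Enabling feature: in ring B (central) and ring C (terminal) C2 is the only C–H ortho to the C1 carbonyl because C6 carries a methyl group, and ring A has OCH3 at C2 and CH3 at C6 and so no ortho hydrogen; carbonyl-guided metalation can reach only the two wanted carbons.
Forward: no ring is built. Ring A acid (ortho-lithiation and methylation of 2,4,5-trimethoxybenzoic acid) is joined to ring B, the A–B acid is joined to ring C, and both hydroxyls are installed last on the complete A–B–C chain.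
Ring C keeps its carboxyl as a 4-nitrobenzyl ester through the key step, so both directing groups are ester carbonyls; hydrogenolysis then frees the acid.
Stereochemistry: the target has no stereocenter and no double-bond geometry, so none has to be set.

Key step: step 7

**Step 1**
Reactants: 1 2,4,5-trimethoxybenzoic acid
Product: 3 2,4,5-trimethoxy-6-methylbenzoic acid, via dilithio carboxylate 2 (not isolated)
Conditions: s-BuLi (2.2 equiv), TMEDA, THF, −78 °C; MeI, −78 °C to rt; aq. HCl
Reagents that add atoms: iodomethane, CI
Why: Directed ortho-metalation of the unprotected benzoic acid, in which the lithium carboxylate holds s-BuLi/TMEDA next to C6 (its only ortho C–H, further acidified by the neighbouring 5-methoxy group) in preference to C3, and the aryllithium is then alkylated by iodomethane in an SN2 reaction.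

**Step 2**
Reactants: 4 4-hydroxy-2-methylbenzoic acid
Product: 5 benzyl 4-hydroxy-2-methylbenzoate
Conditions: BnBr, KHCO3, DMF, 40 °C
Reagents that add atoms: benzyl bromide, BrCc1ccccc1
Why: Chemoselective SN2 O-alkylation of the carboxylate, since KHCO3 deprotonates the carboxylic acid but not the phenol.

**Step 3**
Reactants: 3 2,4,5-trimethoxy-6-methylbenzoic acid; 5 benzyl 4-hydroxy-2-methylbenzoate
Product: 7 benzyl 2-methyl-4-[(2,4,5-trimethoxy-6-methylbenzoyl)oxy]benzoate, via acid chloride 6 (not isolated)
Conditions: (COCl)2, cat. DMF, CH2Cl2, 0 °C to rt; evaporate; 5, Et3N, cat. DMAP, CH2Cl2, 0 °C to rt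
Reagents that add atoms: none
Why: Oxalyl chloride with catalytic DMF converts the acid into its chloride through the chloroiminium salt, and the phenol of 5 is then acylated under DMAP catalysis (nucleophilic acyl substitution), the usual way to attach 2,6-disubstituted electron-rich benzoyl groups to phenols in depside work.

**Step 4**
Reactants: 7 benzyl 2-methyl-4-[(2,4,5-trimethoxy-6-methylbenzoyl)oxy]benzoate
Product: 8 2-methyl-4-[(2,4,5-trimethoxy-6-methylbenzoyl)oxy]benzoic acid
Conditions: H2 (1 atm), 10% Pd/C, EtOAc, rt
Reagents that add atoms: none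
Why: Palladium-catalysed hydrogenolysis of the benzylic C–O bond should free the carboxylic acid while the aryl ester, the methoxy groups and the arenes stay untouched.

**Step 5**
Reactants: 4 4-hydroxy-2-methylbenzoic acid
Product: 9 4-nitrobenzyl 4-hydroxy-2-methylbenzoate
Conditions: 4-nitrobenzyl bromide, KHCO3, DMF, rt
Reagents that add atoms: 4-nitrobenzyl bromide, BrCc1ccc(cc1)[N+](=O)[O-]
Why: The same chemoselective SN2 carboxylate alkylation as in step 2, here installing an ester that resists hot acid and oxidants and is cleaved later by hydrogenation.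

**Step 6**
Reactants: 8 2-methyl-4-[(2,4,5-trimethoxy-6-methylbenzoyl)oxy]benzoic acid; 9 4-nitrobenzyl 4-hydroxy-2-methylbenzoate
Product: 10 4-nitrobenzyl 2-methyl-4-({2-methyl-4-[(2,4,5-trimethoxy-6-methylbenzoyl)oxy]benzoyl}oxy)benzoate
Conditions: EDC·HCl, cat. DMAP, CH2Cl2, 0 °C to rt
Reagents that add atoms: none
Why: Steglich esterification, in which the carbodiimide activates the singly ortho-substituted acid as its O-acylisourea and DMAP relays the acyl group to the phenol, while the doubly ortho-shielded ring A ester is not attacked.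

**Step 7**
Reactants: 10 4-nitrobenzyl 2-methyl-4-({2-methyl-4-[(2,4,5-trimethoxy-6-methylbenzoyl)oxy]benzoyl}oxy)benzoate
Product: 12 4-nitrobenzyl 2-hydroxy-4-({2-hydroxy-6-methyl-4-[(2,4,5-trimethoxy-6-methylbenzoyl)oxy]benzoyl}oxy)-6-methylbenzoate, via bis(trifluoroacetate) 11 (not isolated)
Conditions: [RuCl2(p-cymene)]2 (5 mol %), K2S2O8 (4 equiv), CF3CO2H/(CF3CO)2O, 80 °C; then pH 7 phosphate buffer/EtOAc, rt
Reagents that add atoms: trifluoroacetic acid, OC(=O)C(F)(F)F
Why: Each ester carbonyl oxygen binds the cationic divalent ruthenium trifluoroacetate formed from [RuCl2(p-cymene)]2, carboxylate-assisted deprotonation of the adjacent C2–H gives a five-membered ruthenacycle, persulfate oxidizes it to tetravalent ruthenium, and C–O reductive elimination gives the aryl trifluoroacetate, which the anhydride keeps capped until the buffered work-up hydrolyzes it. The closest known reaction is the ruthenium-catalysed ester-directed ortho C–H hydroxylation of alkyl benzoates with the same reagents, run here at two benzoate sites of one molecule. No ring is closed and no stereocenter is formed. The step needs site selectivity for C2 of ring B and ring C, which is secured by the C6 methyl groups blocking the second ortho position, by the absence of any ortho hydrogen on ring A, and by the preference of weakly coordinating esters for a five-membered metallacycle on the acyl ring over a six-membered one on the phenoxy ring. It also needs ring A to survive, which rests on deactivation of that ring by its own ester carbonyl, on the shielding of its single C–H between two methoxy groups, and on the low solubility of K2S2O8 in the acidic medium. The 4-nitrobenzyl ester is inert to hot acid and oxidant and supplies the directing carbonyl for ring C.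

**Step 8**
Reactants: 12 4-nitrobenzyl 2-hydroxy-4-({2-hydroxy-6-methyl-4-[(2,4,5-trimethoxy-6-methylbenzoyl)oxy]benzoyl}oxy)-6-methylbenzoate
Product: 13 2-hydroxy-4-({2-hydroxy-6-methyl-4-[(2,4,5-trimethoxy-6-methylbenzoyl)oxy]benzoyl}oxy)-6-methylbenzoic acid
Conditions: H2 (1 atm), 10% Pd/C, EtOAc/AcOH, rt
Reagents that add atoms: none
Why: Hydrogenation reduces the nitro group to the aniline and hydrogenolyzes the benzylic C–O bond of the resulting 4-aminobenzyl ester, a neutral release of the carboxylic acid that should leave both depside ester bonds and the phenols intact.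

**Compound list**
1 | 2,4,5-trimethoxybenzoic acid | COc1cc(OC)c(C(=O)O)cc1OC | starting material
2 | lithium 6-lithio-2,4,5-trimethoxybenzoate (dilithio carboxylate) | COc1cc(OC)c(C(=O)O[Li])c([Li])c1OC | intermediate
3 | 2,4,5-trimethoxy-6-methylbenzoic acid | COc1cc(OC)c(C(=O)O)c(C)c1OC | intermediate
4 | 4-hydroxy-2-methylbenzoic acid | Cc1cc(O)ccc1C(=O)O | starting material
5 | benzyl 4-hydroxy-2-methylbenzoate | Cc1cc(O)ccc1C(=O)OCc1ccccc1 | intermediate
6 | 2,4,5-trimethoxy-6-methylbenzoyl chloride | COc1cc(OC)c(C(Cl)=O)c(C)c1OC | intermediate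
7 | benzyl 2-methyl-4-[(2,4,5-trimethoxy-6-methylbenzoyl)oxy]benzoate | COc1cc(OC)c(C(=O)Oc2ccc(C(=O)OCc3ccccc3)c(C)c2)c(C)c1OC | intermediate
8 | 2-methyl-4-[(2,4,5-trimethoxy-6-methylbenzoyl)oxy]benzoic acid | COc1cc(OC)c(C(=O)Oc2ccc(C(=O)O)c(C)c2)c(C)c1OC | intermediate
9 | 4-nitrobenzyl 4-hydroxy-2-methylbenzoate | Cc1cc(O)ccc1C(=O)OCc1ccc(cc1)[N+](=O)[O-] | intermediate
10 | 4-nitrobenzyl 2-methyl-4-({2-methyl-4-[(2,4,5-trimethoxy-6-methylbenzoyl)oxy]benzoyl}oxy)benzoate (dideoxy tridepside ester) | COc1cc(OC)c(C(=O)Oc2ccc(C(=O)Oc3ccc(C(=O)OCc4ccc(cc4)[N+](=O)[O-])c(C)c3)c(C)c2)c(C)c1OC | intermediate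
11 | bis(trifluoroacetate) of 12 (both new C2 oxygens acylated) | COc1cc(OC)c(C(=O)Oc2cc(C)c(C(=O)Oc3cc(C)c(C(=O)OCc4ccc(cc4)[N+](=O)[O-])c(OC(=O)C(F)(F)F)c3)c(OC(=O)C(F)(F)F)c2)c(C)c1OC | intermediate
12 | 4-nitrobenzyl 2-hydroxy-4-({2-hydroxy-6-methyl-4-[(2,4,5-trimethoxy-6-methylbenzoyl)oxy]benzoyl}oxy)-6-methylbenzoate | COc1cc(OC)c(C(=O)Oc2cc(C)c(C(=O)Oc3cc(C)c(C(=O)OCc4ccc(cc4)[N+](=O)[O-])c(O)c3)c(O)c2)c(C)c1OC | intermediate
13 | 2-hydroxy-4-({2-hydroxy-6-methyl-4-[(2,4,5-trimethoxy-6-methylbenzoyl)oxy]benzoyl}oxy)-6-methylbenzoic acid (CNP0328932.0) | COc1cc(OC)c(C(=O)Oc2cc(C)c(C(=O)Oc3cc(C)c(C(=O)O)c(O)c3)c(O)c2)c(C)c1OC | target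

**Count and risks**
Total step count: 8. Longest linear sequence: 6 steps (steps 1, 3, 4, 6, 7, 8; the branch through steps 2, 3, 4, 6, 7, 8 is equally long).

Steps most likely to fail:

1. Step 7. Persulfate may oxidize the trimethoxyarene of ring A by single-electron transfer, leading to oxidative demethylation. The hot acid/anhydride medium may ionize the electron-rich, doubly ortho-substituted ring A ester and scramble the depside bonds. The second oxygenation may stall, or metalation may occur ortho to an ester oxygen through a six-membered ruthenacycle. The fallback sets out from 10 and replaces oxidative oxygenation by redox-neutral borylation followed by boron-to-oxygen exchange. Ester-directed ortho C–H borylation ([Ir(OMe)(cod)]2, P[3,5-(CF3)2C6H3]3, B2pin2, octane, 80 °C) should place a boronate at C2 of ring B and ring C and give the bis(pinacolboronate) F1. Brief oxidation with Oxone (2KHSO5·KHSO4·K2SO4) in aqueous acetone at rt should then convert both C–B bonds into C–OH. The route is rejoined at 12.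

2. Step 1. Deprotonation may be poorly site-selective, with C3 between two methoxy groups competing with C6, and s-BuLi may add to the carboxylate. The fallback sets out from 1 and uses the stronger tertiary amide director. Coupling with diethylamine (EDC·HCl, HOBt, CH2Cl2) should give N,N-diethyl-2,4,5-trimethoxybenzamide F2. Treatment with s-BuLi/TMEDA in THF at −78 °C should give the 6-lithio amide F3, and iodomethane then N,N-diethyl-2,4,5-trimethoxy-6-methylbenzamide F4. Partial reduction of the hindered amide with Cp2Zr(H)Cl in THF at rt should give 2,4,5-trimethoxy-6-methylbenzaldehyde F5. Pinnick oxidation (NaClO2, NaH2PO4, 2-methyl-2-butene, t-BuOH/H2O) returns the route to 3.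

3. Step 3. Acyl transfer at the doubly ortho-substituted carbonyl may be slow, and the electron-rich acid chloride may decompose before the phenol is acylated. The fallback sets out from 3 and 5 and changes from base-mediated substitution at a shielded carbonyl to acylation by a linear acylium ion. Trifluoroacetic anhydride in toluene at rt should convert 3 into 2,4,5-trimethoxy-6-methylbenzoic trifluoroacetic anhydride F6, which ionizes to the acylium ion and is captured by the phenol of 5. The route is rejoined at 7.

**Further compounds**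
F1 | step 7 | 4-nitrobenzyl ester of the tridepside bearing pinacolboronate groups at C2 of ring B and ring C (bis(pinacolboronate)) | COc1cc(OC)c(C(=O)Oc2cc(C)c(C(=O)Oc3cc(C)c(C(=O)OCc4ccc(cc4)[N+](=O)[O-])c(B5OC(C)(C)C(C)(C)O5)c3)c(B6OC(C)(C)C(C)(C)O6)c2)c(C)c1OC
F2 | step 1 | N,N-diethyl-2,4,5-trimethoxybenzamide | CCN(CC)C(=O)c1cc(OC)c(OC)cc1OC
F3 | step 1 | N,N-diethyl-6-lithio-2,4,5-trimethoxybenzamide | CCN(CC)C(=O)c1c([Li])c(OC)c(OC)cc1OC
F4 | step 1 | N,N-diethyl-2,4,5-trimethoxy-6-methylbenzamide | CCN(CC)C(=O)c1c(C)c(OC)c(OC)cc1OC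
F5 | step 1 | 2,4,5-trimethoxy-6-methylbenzaldehyde | COc1cc(OC)c(C=O)c(C)c1OC
F6 | step 3 | 2,4,5-trimethoxy-6-methylbenzoic trifluoroacetic anhydride | COc1cc(OC)c(C(=O)OC(=O)C(F)(F)F)c(C)c1OC
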